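**Plan**

1. Numbering: five-membered ring C1 (carbinol), C2, C3 (C=O), C4 (methyl), C5; seven-membered ring C5, C6 (OH), C7, C8 (O-angeloyl), C9, C10 (methyl), C1; C11 is the acetoxy carbon on C7. β is the face of the C10 methyl group, α the opposite face.
2. Retrosynthesis: the C1–O and C6–O bonds and the two ester C–O bonds are cut first, then the C11 methyl groups, then the seven-membered ring at C6–C7 and C9–C10, and last the five-membered ring at C1–C5.
3. Enabling feature: C7 (carrying C11 at the ester level), C8 (oxygen) and C9 (CH2) are the three carbons of a 2-siloxyvinyl carbenoid. C6=C5–C1=C10, with C5–C1 as the fusion bond of the five-membered ring, is the s-cis-locked diene of a 1,2-dialkylidenecyclopentane.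
4. Forward: crotylboration and ketalisation give an enyne; palladium cycloisomerisation closes the five-membered ring; carbenoid cyclopropanation and Cope rearrangement close the seven-membered ring; then C8/C7, C11, the esters, C6 and finally C1.
5. Stereochemistry: C4 (from the crotylboration) and the chiral rhodium carboxylate fix the diene face and so C10. C10 steers the reduction that sets C8 and C7. The C7 side chain steers hydride to C6. The C10 methyl and C6 oxygen steer the oxidant to the α face of C1. C4 is erased at the end.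

Key step: step 8

Assumption: the facial preferences of (S)-TRIP (aldehyde Si face) and of Rh2(R-PTAD)4 (diene face anti to the C4 methyl) are taken from the closest reported cases; if a trial shows the opposite sense for either, its antipode is used so that C4 of 11 is S and C10 of 13 is S.

**Route**

Step 1
Reactants: 1 methyl acetoacetate
Product: 2 methyl 2-diazo-3-oxobutanoate
Conditions: 4-acetamidobenzenesulfonyl azide, Et3N, MeCN, 0 → 23 °C
Reagents that add atoms: 4-acetamidobenzenesulfonyl azide, CC(=O)Nc1ccc(cc1)S(=O)(=O)N=[N+]=[N-]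
Why: Regitz diazo transfer to the doubly activated methylene of a β-keto ester is routine and leaves both carbonyl groups untouched.

Step 2
Reactants: 2 methyl 2-diazo-3-oxobutanoate
Product: 3 methyl 2-diazo-3-(tert-butyldimethylsilyloxy)but-3-enoate
Conditions: t-BuMe2SiOTf, Et3N, CH2Cl2, 0 °C
Reagents that add atoms: tert-butyldimethylsilyl triflate, CC(C)(C)[Si](C)(C)OS(=O)(=O)C(F)(F)F
Why: Soft enolisation of the acetyl group (silyl enol ether formation with silyl triflate and amine) gives the 2-siloxyvinyl diazoacetate, the diazo group being inert to these conditions.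

Step 3
Reactants: 4 pent-3-yn-1-ol
Product: 5 pent-3-ynal
Conditions: Dess–Martin periodinane, pyridine, CH2Cl2, 0 °C; crude solution used at once
Reagents that add atoms: none
Why: Dess–Martin oxidation under buffered, non-basic conditions should give the β,γ-alkynyl aldehyde without isomerisation to the allenyl aldehyde.

Step 4
Reactants: 5 pent-3-ynal; 6 (E)-crotylboronic acid pinacol ester
Product: 8 (3S,4R)-3-methyloct-1-en-6-yn-4-ol, via pinacol borate 7 (not isolated)
Conditions: (S)-TRIP [(S)-3,3'-bis(2,4,6-triisopropylphenyl)-1,1'-binaphthyl-2,2'-diyl hydrogen phosphate] (5 mol%), toluene, −30 °C; aq. NaHCO3 work-up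
Reagents that add atoms: none
Why: Chiral phosphoric acid-catalysed crotylboration runs through a closed chair (Zimmerman–Traxler) transition state, so the E-crotyl unit gives the anti adduct and (S)-TRIP selects the aldehyde Si face, which sets 3S (the later C4) and 4R.

Step 5
Reactants: 8 (3S,4R)-3-methyloct-1-en-6-yn-4-ol
Product: 9 (3S)-3-methyloct-1-en-6-yn-4-one
Conditions: Dess–Martin periodinane, pyridine, CH2Cl2, 0 °C
Reagents that add atoms: none
Why: Dess–Martin oxidation is neutral enough to keep the allylic α-stereocentre and to leave the alkene and alkyne out of conjugation.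

Step 6
Reactants: 9 (3S)-3-methyloct-1-en-6-yn-4-one
Product: 10 2-[(2S)-but-3-en-2-yl]-2-(but-2-yn-1-yl)-1,3-dioxolane
Conditions: Me3SiOCH2CH2OSiMe3, Me3SiOTf (5 mol%), CH2Cl2, −78 → −20 °C; pyridine quench
Reagents that add atoms: 1,2-bis(trimethylsilyloxy)ethane, C[Si](C)(C)OCCO[Si](C)(C)C
Why: Noyori ketalisation is aprotic and cold, so it should neither epimerise the α-centre nor move the unsaturation, and the dioxolane then locks that centre.

Step 7
Reactants: 10 2-[(2S)-but-3-en-2-yl]-2-(but-2-yn-1-yl)-1,3-dioxolane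
Product: 11 (6S,8E)-8-ethylidene-6-methyl-7-methylidene-1,4-dioxaspiro[4.4]nonane (diene; spiro C6 = C4 of the target numbering)
Conditions: Pd(OAc)2 (5 mol%), PPh3 (10 mol%), benzene, 60 °C
Reagents that add atoms: none
Why: Trost enyne cycloisomerisation (alkyne hydropalladation, 5-exo carbopalladation of the vinyl group, β-hydride elimination from C5 as the only β-hydrogen) gives the 1,2-dialkylidenecyclopentane, syn hydropalladation fixing the E-ethylidene and the stereocentre staying untouched.

Step 8
Reactants: 11 diene; 3 methyl 2-diazo-3-(tert-butyldimethylsilyloxy)but-3-enoate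
Product: 13 methyl 8-(tert-butyldimethylsilyloxy)-3,3-(ethylenedioxy)-12,13-dinorguaia-1(5),7-dien-11-oate (4α-methyl; 10β-methyl; 10S), via spiro divinylcyclopropane 12 (not isolated)
Conditions: Rh2(R-PTAD)4 (1 mol%), hexanes, slow addition of 3 (1.8 equiv), −26 → 23 °C
Reagents that add atoms: none
Why: Rh2(R-PTAD)4 turns 3 into a donor/acceptor vinylcarbenoid of divalent rhodium that cyclopropanates the 1,1-disubstituted C5=C6 methylene of 11, the siloxyvinyl group ending up cis to the C1=C10 arm in spiro cyclopropane 12. 12 rearranges below room temperature by a boat-shaped Cope ([3,3]) shift that breaks C5–C7 and joins C9 to C10, so the seven-membered ring closes by sigmatropic rearrangement of a cis-divinylcyclopropane and not by direct cyclisation; the closest known reaction type is the formal [4+3] cycloaddition of 2-siloxyvinyldiazoacetates with open-chain and semicyclic dienes under this catalyst. The one new stereocentre, C10, follows from the E geometry of the ethylidene group, relayed through the boat transition state, and from the diene face that the carbenoid adds to. That face is the one anti to the allylic C4 methyl group, and the catalyst antipode is chosen to reinforce it, which should give 10S with the C4 and C10 methyl groups trans. The step needs site selectivity (methylene over ethylidene) and face selectivity: the first rests on the low reactivity of trisubstituted alkenes toward these bulky carbenoids, the second on the matched pair of substrate and catalyst. Material from the minor enantiomer of 11 ends up as diastereomers that are separated, and any trans-divinylcyclopropane should converge on 13 on gentle warming.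

Step 9
Reactants: 13 cycloadduct
Product: 14 methyl 3,3-(ethylenedioxy)-8-oxo-12,13-dinorguai-1(5)-en-11-oate (4α-methyl; 10β-methyl; C7 epimers and enol)
Conditions: HF·pyridine, pyridine, THF, 0 °C
Reagents that add atoms: none
Why: Protodesilylation of the silyl enol ether with buffered HF frees the β-keto ester, whose C7 centre equilibrates through the enol, while the dioxolane survives the buffered medium.

Step 10
Reactants: 14 β-keto ester
Product: 15 methyl 3,3-(ethylenedioxy)-8β-hydroxy-12,13-dinorguai-1(5)-en-11-oate (7β-CO2Me; 7S,8R)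
Conditions: Zn(BH4)2, Et2O, −20 °C; aq. NH4Cl
Reagents that add atoms: none
Why: Chelation-controlled reduction with Zn(BH4)2 attacks the zinc-bridged keto ester from the side of the C7 hydrogen and so gives the cis hydroxy ester, and because the C7 epimers interconvert the hydride should enter from the α face, away from the pseudoaxial C10 methyl group, setting 8β-OH and 7β-CO2Me.

Step 11
Reactants: 15 cis β-hydroxy ester
Product: 17 3,3-(ethylenedioxy)guai-1(5)-ene-8β,11-diol (7β side chain), via hydroxy methyl ketone 16 (not isolated)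
Conditions: MeMgBr (6 equiv), THF, 0 → 23 °C; aq. NH4Cl
Reagents that add atoms: methylmagnesium bromide, C[Mg]Br
Why: Double Grignard addition to the ester through the methyl ketone builds the C11 carbinol, the C8 alkoxide formed first being a poor leaving group, and no stereocentre is touched.

Step 12
Reactants: 17 diol; 18 angelic acid
Product: 20 3,3-(ethylenedioxy)-11-hydroxyguai-1(5)-en-8β-yl angelate, via mixed anhydride 19 (not isolated)
Conditions: 18 (3 equiv), 2,4,6-Cl3C6H2COCl, Et3N, toluene, 23 °C; then 17, 75 °C (no DMAP)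
Reagents that add atoms: none
Why: Yamaguchi esterification through the mixed anhydride acylates only the secondary C8 hydroxyl, the tertiary C11 hydroxyl being inert, and the DMAP-free protocol should keep the Z geometry of the angelate.

Step 13
Reactants: 20 8β-angelate
Product: 21 11-acetoxy-3,3-(ethylenedioxy)guai-1(5)-en-8β-yl angelate
Conditions: Ac2O (10 equiv), DMAP (0.3 equiv), Et3N, CH2Cl2, 35 °C
Reagents that add atoms: acetic anhydride, CC(=O)OC(C)=O
Why: DMAP-catalysed acylation with excess anhydride esterifies the tertiary alcohol, which is the only free hydroxyl at this stage.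

Step 14
Reactants: 21 angelate acetate
Product: 22 11-acetoxy-3,3-(ethylenedioxy)-6-oxoguai-1(5)-en-8β-yl angelate
Conditions: Rh2(cap)4 [dirhodium tetrakis(caprolactamate)] (1 mol%), t-BuOOH (70% aq., 5 equiv), ClCH2CH2Cl, 40 °C
Reagents that add atoms: tert-butyl hydroperoxide, CC(C)(C)OO
Why: Dirhodium caprolactamate/t-BuOOH allylic oxidation should convert C6, the only allylic methylene not flanked by the dioxolane, into the enone, since C2 and C4 are deactivated by the adjacent ketal carbon (as C4 is in 3-oxygenated Δ5-steroids) and the tertiary C10 position cannot give a ketone; base is left out to spare the β-acyloxy ketone.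

Step 15
Reactants: 22 C6 enone
Product: 23 11-acetoxy-3,3-(ethylenedioxy)-6β-hydroxyguai-1(5)-en-8β-yl angelate (6R)
Conditions: LiBH(s-Bu)3 (1.2 equiv), THF, −78 °C; AcOH, −78 °C
Reagents that add atoms: none
Why: L-Selectride reduces the β,β-disubstituted enone 1,2 from the α face, opposite to the bulky C7 side chain (steric approach control), which sets the 6β-hydroxyl, and at −78 °C it should spare the acetate and the β-substituted angelate.

Step 16
Reactants: 23 6β-alcohol
Product: 24 11-acetoxy-6β-hydroxy-3-oxoguai-1(5)-en-8β-yl angelate (C4 now labile)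
Conditions: PPTS (0.2 equiv), acetone/H2O (10:1), 40 °C
Reagents that add atoms: water, O
Why: Mild acid-catalysed dioxolane hydrolysis frees the C3 ketone, and any drift of the alkene into conjugation or epimerisation at C4 is harmless because all isomers give the same dienol ether in the next step.

Step 17
Reactants: 24 C3 ketone
Product: 25 11-acetoxy-3,6β-bis(trimethylsilyloxy)guaia-1(5),3-dien-8β-yl angelate (2-siloxycyclopentadiene)
Conditions: Me3SiOTf (3 equiv), Et3N (5 equiv), CH2Cl2, 0 → 40 °C; non-aqueous work-up, used crude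
Reagents that add atoms: trimethylsilyl triflate, C[Si](C)(C)OS(=O)(=O)C(F)(F)F
Why: Soft enolisation silylates the C6 hydroxyl and converts the ketone into the silyl dienol ether, which should settle by reversible enolisation and 1,5-hydrogen shifts on the cyclopentadiene with both ring double bonds tetrasubstituted (C3=C4 and C5=C1), erasing C4.

Step 18
Reactants: 25 siloxycyclopentadiene
Product: 28 CNP0273287.1, (1R,6R,7S,8R,10S)-11-acetoxy-1α,6β-dihydroxy-3-oxoguai-4-en-8β-yl angelate, via epoxy silyl enol ether 26 (not isolated), via bis-silyl ether 27 (not isolated)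
Conditions: dimethyldioxirane (1.1 equiv, acetone), CH2Cl2, −78 → −40 °C; then citric acid (cat.), MeOH/H2O, 0 °C
Reagents that add atoms: dimethyldioxirane, CC1(C)OO1
Why: In this vinylogous Rubottom oxidation the dioxirane should epoxidise the terminal C5=C1 bond of the siloxydiene from the α face, anti to the C10 methyl and C6 siloxy groups, the epoxide opens with the push of the enol ether to the C4=C5 enone and sets the 1α-oxygen, and mild acid removes both trimethylsilyl groups.

**Compound list**

1 | methyl acetoacetate | COC(=O)CC(C)=O | starting material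
2 | methyl 2-diazo-3-oxobutanoate | COC(=O)C(=[N+]=[N-])C(C)=O | intermediate
3 | methyl 2-diazo-3-(tert-butyldimethylsilyloxy)but-3-enoate | COC(=O)C(=[N+]=[N-])C(=C)O[Si](C)(C)C(C)(C)C | intermediate
4 | pent-3-yn-1-ol | CC#CCCO | starting material
5 | pent-3-ynal | CC#CCC=O | intermediate
6 | (E)-crotylboronic acid pinacol ester | C/C=C/CB1OC(C)(C)C(C)(C)O1 | starting material
7 | pinacol borate of 8 (not isolated) | C=C[C@H](C)[C@@H](CC#CC)OB1OC(C)(C)C(C)(C)O1 | intermediate
8 | (3S,4R)-3-methyloct-1-en-6-yn-4-ol | C=C[C@H](C)[C@H](O)CC#CC | intermediate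
9 | (3S)-3-methyloct-1-en-6-yn-4-one | C=C[C@H](C)C(=O)CC#CC | intermediate
10 | 2-[(2S)-but-3-en-2-yl]-2-(but-2-yn-1-yl)-1,3-dioxolane | C=C[C@H](C)C1(CC#CC)OCCO1 | intermediate
11 | (6S,8E)-8-ethylidene-6-methyl-7-methylidene-1,4-dioxaspiro[4.4]nonane | C/C=C1\CC2(OCCO2)[C@@H](C)C1=C | intermediate
12 | spiro cis-divinylcyclopropane (C5 spiro; C7 bearing CO2Me and the siloxyvinyl group cis to the ethylidene arm; not isolated) | COC(=O)[C@@]1(C(=C)O[Si](C)(C)C(C)(C)C)C[C@@]12[C@H](C)C3(OCCO3)C/C2=C\C | intermediate
13 | methyl 8-(tert-butyldimethylsilyloxy)-3,3-(ethylenedioxy)-12,13-dinorguaia-1(5),7-dien-11-oate (4α-Me, 10β-Me) | COC(=O)C1=C(O[Si](C)(C)C(C)(C)C)C[C@H](C)C2=C(C1)[C@H](C)C3(OCCO3)C2 | intermediate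
14 | methyl 3,3-(ethylenedioxy)-8-oxo-12,13-dinorguai-1(5)-en-11-oate (C7 epimers/enol) | COC(=O)C1C(=O)C[C@H](C)C2=C(C1)[C@H](C)C3(OCCO3)C2 | intermediate
15 | methyl 3,3-(ethylenedioxy)-8β-hydroxy-12,13-dinorguai-1(5)-en-11-oate (7β-CO2Me) | O[C@@H]1C[C@H](C)C2=C(C[C@@H]1C(=O)OC)[C@H](C)C3(OCCO3)C2 | intermediate
16 | 7β-acetyl-8β-hydroxy methyl ketone (not isolated) | O[C@@H]1C[C@H](C)C2=C(C[C@@H]1C(C)=O)[C@H](C)C3(OCCO3)C2 | intermediate
17 | 3,3-(ethylenedioxy)guai-1(5)-ene-8β,11-diol | O[C@@H]1C[C@H](C)C2=C(C[C@@H]1C(C)(C)O)[C@H](C)C3(OCCO3)C2 | intermediate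
18 | angelic acid, (Z)-2-methylbut-2-enoic acid | C/C=C(/C)C(=O)O | starting material
19 | angelic 2,4,6-trichlorobenzoic anhydride (not isolated) | C/C=C(/C)C(=O)OC(=O)c1c(Cl)cc(Cl)cc1Cl | intermediate
20 | 3,3-(ethylenedioxy)-11-hydroxyguai-1(5)-en-8β-yl angelate | C/C=C(/C)C(=O)O[C@@H]1C[C@H](C)C2=C(C[C@@H]1C(C)(C)O)[C@H](C)C3(OCCO3)C2 | intermediate
21 | 11-acetoxy-3,3-(ethylenedioxy)guai-1(5)-en-8β-yl angelate | C/C=C(/C)C(=O)O[C@@H]1C[C@H](C)C2=C(C[C@@H]1C(C)(C)OC(C)=O)[C@H](C)C3(OCCO3)C2 | intermediate
22 | 11-acetoxy-3,3-(ethylenedioxy)-6-oxoguai-1(5)-en-8β-yl angelate | C/C=C(/C)C(=O)O[C@@H]1C[C@H](C)C2=C(C(=O)[C@@H]1C(C)(C)OC(C)=O)[C@H](C)C3(OCCO3)C2 | intermediate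
23 | 11-acetoxy-3,3-(ethylenedioxy)-6β-hydroxyguai-1(5)-en-8β-yl angelate | C/C=C(/C)C(=O)O[C@@H]1C[C@H](C)C2=C([C@H](O)[C@@H]1C(C)(C)OC(C)=O)[C@H](C)C3(OCCO3)C2 | intermediate
24 | 11-acetoxy-6β-hydroxy-3-oxoguai-1(5)-en-8β-yl angelate | C/C=C(/C)C(=O)O[C@@H]1C[C@H](C)C2=C([C@H](O)[C@@H]1C(C)(C)OC(C)=O)[C@H](C)C(=O)C2 | intermediate
25 | 11-acetoxy-3,6β-bis(trimethylsilyloxy)guaia-1(5),3-dien-8β-yl angelate | C/C=C(/C)C(=O)O[C@@H]1C[C@H](C)C2=C(C(C)=C(O[Si](C)(C)C)C2)[C@H](O[Si](C)(C)C)[C@@H]1C(C)(C)OC(C)=O | intermediate
26 | 1α,5α-epoxide of 25 (not isolated) | C/C=C(/C)C(=O)O[C@@H]1C[C@H](C)[C@]23O[C@@]3(C(C)=C(O[Si](C)(C)C)C2)[C@H](O[Si](C)(C)C)[C@@H]1C(C)(C)OC(C)=O | intermediate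
27 | 1α,6β-bis-O-trimethylsilyl ether of 28 (not isolated) | C/C=C(/C)C(=O)O[C@@H]1C[C@H](C)[C@]2(O[Si](C)(C)C)CC(=O)C(C)=C2[C@H](O[Si](C)(C)C)[C@@H]1C(C)(C)OC(C)=O | intermediate
28 | CNP0273287.1, (1R,6R,7S,8R,10S)-11-acetoxy-1α,6β-dihydroxy-3-oxoguai-4-en-8β-yl angelate | C/C=C(/C)C(=O)O[C@@H]1C[C@H](C)[C@]2(O)CC(=O)C(C)=C2[C@H](O)[C@@H]1C(C)(C)OC(C)=O | target

**Count**

Total steps: 18. Longest linear sequence: 16 steps (4 → 28, steps 3 to 18).

**Steps most likely to fail**

Step 14. Hydrogen abstraction may also occur at the tertiary C10–H or next to the dioxolane, and over-oxidation or β-elimination of the acyloxy groups may erode the yield. The fallback sets out from 21 and replaces the radical oxidation by an ene reaction: SeO2 (0.5 equiv) and t-BuOOH in CH2Cl2 at 23 °C (ene reaction followed by [2,3]-sigmatropic shift, which prefers a ring CH2 over a CH) should give the C6 allylic alcohol F1 as a mixture of C6 epimers. Dess–Martin periodinane with pyridine then oxidises it to enone 22, where the route is rejoined.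

Step 18. The oxidant may attack the enol ether carbon C4 (α-hydroxylation) or the β face, or over-oxidise the electron-rich diene. The fallback sets out from 25 and uses a cycloaddition instead of an epoxidation: photooxygenation (O2, visible light, tetraphenylporphyrin, CH2Cl2, −78 °C) adds singlet oxygen across C1 and C3 from the α face to give the bridged endoperoxide F2, which collapses by oxygen-to-oxygen silyl shift to the γ-silylperoxy enone F3. PPh3 reduces the peroxide to 27, and the acid work-up of step 18 then gives 28.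

Step 10. Facial selectivity at C8 may be poor, or the trans hydroxy ester may form. The fallback sets out from 14 and uses catalyst control followed by inversion at C8: hydrogenation with dynamic kinetic resolution (H2 50 atm, RuCl2[(S)-BINAP], CH2Cl2, 50 °C) should fix 8S and, through the trans preference of cyclic substrates, 7S, giving the trans hydroxy ester F4. MeMgBr converts it into the 8α-hydroxy diol F5, Dess–Martin periodinane gives the hydroxy ketone F6, and LiBH(s-Bu)3 at −78 °C adds hydride anti to the C7 side chain to give diol 17, where the route is rejoined.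

**Further compounds**

F1 | step 14 | 11-acetoxy-3,3-(ethylenedioxy)-6-hydroxyguai-1(5)-en-8β-yl angelate (C6 epimers) | C/C=C(/C)C(=O)O[C@@H]1C[C@H](C)C2=C(C(O)[C@@H]1C(C)(C)OC(C)=O)[C@H](C)C3(OCCO3)C2
F2 | step 18 | 1α,3α-epidioxy adduct of 25 (bridged endoperoxide, C4=C5) | C/C=C(/C)C(=O)O[C@@H]1C[C@H](C)[C@]23OO[C@](O[Si](C)(C)C)(C2)C(C)=C3[C@H](O[Si](C)(C)C)[C@@H]1C(C)(C)OC(C)=O
F3 | step 18 | 1α-(trimethylsilylperoxy)-6β-(trimethylsilyloxy) enone | C/C=C(/C)C(=O)O[C@@H]1C[C@H](C)[C@]2(OO[Si](C)(C)C)CC(=O)C(C)=C2[C@H](O[Si](C)(C)C)[C@@H]1C(C)(C)OC(C)=O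
F4 | step 10 | methyl 3,3-(ethylenedioxy)-8α-hydroxy-12,13-dinorguai-1(5)-en-11-oate (7β-CO2Me, trans) | O[C@H]1C[C@H](C)C2=C(C[C@@H]1C(=O)OC)[C@H](C)C3(OCCO3)C2
F5 | step 10 | 3,3-(ethylenedioxy)guai-1(5)-ene-8α,11-diol | O[C@H]1C[C@H](C)C2=C(C[C@@H]1C(C)(C)O)[C@H](C)C3(OCCO3)C2
F6 | step 10 | 3,3-(ethylenedioxy)-11-hydroxyguai-1(5)-en-8-one (7β side chain) | O=C1C[C@H](C)C2=C(C[C@@H]1C(C)(C)O)[C@H](C)C3(OCCO3)C2
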